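Flavonoid numbering is used: ring A = C5–C8, ring C = O1–C4, ring B = C1'–C6', ring D = the dimethylpyran on C2'/C3'. The first retrosynthetic cut removes three bonds at once: the ring D bonds O3'–C(CH3)2 and C2'–CH=, and the C8–CH2 bond of the prenyl group. Both C5 units go back onto oxygen, as a 1,1-dimethylpropargyl ether on O3' and a prenyl ether on O5.
The second cut opens ring C at O1–C2 and C3–O (Algar–Flynn–Oyamada) and at Cα=Cβ (Claisen–Schmidt), giving acetophenone fragment A and benzaldehyde fragment B. The third cut is C6'–C(CH3)2, to an aryl bromide and a prenylboronate coupled at its γ carbon.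
In the forward direction rings A and B are bought as arenes, ring C is closed from the chalcone, and ring D is closed last.
The enabling feature lies in ring B. O3' sits between C4' (oxygen-bearing, blocked) and C2'–H, so a [3,3] shift from O3' can end productively only at C2'. The vinyl ortho-quinone methide that follows, O=C3'–C2'=CH–CH=C(CH3)2, consists of exactly the six atoms of ring D.
In ring A, O5 has one free ortho carbon (C6) and a free para carbon (C8). The same heating therefore relays the prenyl group O5→C6→C8.
The target has no stereocentre. The transient centres (epoxide, C2/C3 of the dihydroflavonol, C6 of the dienone) are erased, and the chalcone (E) geometry comes from E1cB dehydration.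

Key step: step 11

Assumption: the target SMILES carries no stereodescriptor, so the hindered C2–C1' axis is taken as configurationally undefined and no atropselective step is planned.

Step 1
Reactants: 1 2,4,6-trihydroxyacetophenone
Product: 2 1-[2,6-dihydroxy-4-(methoxymethoxy)phenyl]ethanone
Conditions: MOMCl (1.0 equiv), K2CO3 (1.1 equiv), acetone, 0 °C to rt
Reagents that add atoms: chloromethyl methyl ether (MOMCl), COCCl
Why: Williamson-type O-alkylation that should pick the 4-OH, which is the most acidic hydroxyl and the only one not locked in a hydrogen bond to the acetyl C=O.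

Step 2
Reactants: 2 1-[2,6-dihydroxy-4-(methoxymethoxy)phenyl]ethanone
Product: 3 1-[2-hydroxy-4-(methoxymethoxy)-6-(3-methylbut-2-enyloxy)phenyl]ethanone (fragment A)
Conditions: prenyl bromide (1.05 equiv), K2CO3 (1.2 equiv), acetone, reflux
Reagents that add atoms: 1-bromo-3-methylbut-2-ene (prenyl bromide), CC(C)=CCBr
Why: Williamson ether synthesis on two symmetry-equivalent hydroxyls; once one is alkylated the other is held in a strong chelate to C=O and should resist a second alkylation, as in the usual stop of phloroacetophenone alkylations at the 2-hydroxy-4,6-dialkoxy stage.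

Step 3
Reactants: 4 2-bromo-4,5-dimethoxybenzaldehyde
Product: 5 2-bromo-4,5-dihydroxybenzaldehyde
Conditions: BBr3 (2.5 equiv), CH2Cl2, −78 °C to rt; then H2O
Reagents that add atoms: none
Why: Lewis acid cleavage of aryl methyl ethers by BBr3, which tolerates the aryl bromide and the aldehyde and frees the catechol so that acid-removable groups can replace the methyl groups.

Step 4
Reactants: 5 2-bromo-4,5-dihydroxybenzaldehyde
Product: 6 2-bromo-5-hydroxy-4-(methoxymethoxy)benzaldehyde
Conditions: MOMCl (1.05 equiv), K2CO3 (1.05 equiv), acetone, 0 °C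
Reagents that add atoms: chloromethyl methyl ether (MOMCl), COCCl
Why: Regioselective Williamson-type alkylation; the 4-OH is para to the formyl group and far more acidic than the 5-OH, so one equivalent of weak base and MOMCl should cap only O4 (the later O4').

Step 5
Reactants: 6 2-bromo-5-hydroxy-4-(methoxymethoxy)benzaldehyde
Product: 7 4-bromo-5-(dimethoxymethyl)-2-(methoxymethoxy)phenol
Conditions: HC(OMe)3 (3 equiv), PPTS (5 mol %), MeOH, rt
Reagents that add atoms: trimethyl orthoformate, COC(OC)OC
Why: Acid-catalysed acetalisation with an orthoester as water scavenger; it masks the aldehyde against allylboration by the prenylboronate of the next step, and PPTS at room temperature should leave the aryl MOM ether alone.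

Step 6
Reactants: 7 4-bromo-5-(dimethoxymethyl)-2-(methoxymethoxy)phenol
Product: 9 5-hydroxy-4-(methoxymethoxy)-2-(2-methylbut-3-en-2-yl)benzaldehyde, via coupled dimethyl acetal 8 (not isolated)
Conditions: prenylboronic acid pinacol ester (1.5 equiv), Pd(OAc)2 (3 mol %), 1,1'-bis(di-tert-butylphosphino)ferrocene (3.6 mol %), K3PO4 (aq, 3.5 equiv), THF, 50 °C; then 1 M HCl, THF, 0 °C
Reagents that add atoms: 3-methylbut-2-enylboronic acid pinacol ester, CC(C)=CCB1OC(C)(C)C(C)(C)O1; water, O
Why: γ-Selective Suzuki–Miyaura allylation; the boronate transmetalates with allyl transposition (SE2') so that palladium sits on the tertiary carbon, the bulky electron-rich bisphosphine should force reductive elimination ahead of σ–π–σ slippage to give the 1,1-dimethylallyl arene, and the very labile benzaldehyde acetal is hydrolysed in the cold acidic work-up that leaves the MOM ether in place.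

Step 7
Reactants: 9 5-hydroxy-4-(methoxymethoxy)-2-(2-methylbut-3-en-2-yl)benzaldehyde
Product: 10 4-(methoxymethoxy)-2-(2-methylbut-3-en-2-yl)-5-(2-methylbut-3-yn-2-yloxy)benzaldehyde (fragment B)
Conditions: 3-chloro-3-methylbut-1-yne (2 equiv), K2CO3 (2 equiv), KI (10 mol %), CuI (5 mol %), DMF, N2, 55 °C
Reagents that add atoms: 3-chloro-3-methylbut-1-yne, CC(C)(Cl)C#C
Why: Copper-assisted O-propargylation of a phenol with a tertiary propargylic chloride (allenylidene-type ionisation pathway), the standard entry to aryl 1,1-dimethylpropargyl ethers, run well below the temperature of the Claisen shift.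

Step 8
Reactants: 3 1-[2-hydroxy-4-(methoxymethoxy)-6-(3-methylbut-2-enyloxy)phenyl]ethanone (fragment A); 10 4-(methoxymethoxy)-2-(2-methylbut-3-en-2-yl)-5-(2-methylbut-3-yn-2-yloxy)benzaldehyde (fragment B)
Product: 11 (E)-1-[2-hydroxy-4-(methoxymethoxy)-6-(3-methylbut-2-enyloxy)phenyl]-3-[4-(methoxymethoxy)-2-(2-methylbut-3-en-2-yl)-5-(2-methylbut-3-yn-2-yloxy)phenyl]prop-2-en-1-one
Conditions: KOH (50 % aq), EtOH, rt
Reagents that add atoms: none
Why: Claisen–Schmidt condensation; the aldehyde cannot enolise, E1cB loss of water gives the (E)-enone, and the MOM ethers, prenyl ether, alkyne and alkene are inert to aqueous alcoholic KOH.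

Step 9
Reactants: 11 the (E)-chalcone
Product: 14 3-hydroxy-7-(methoxymethoxy)-5-(3-methylbut-2-enyloxy)-2-[4-(methoxymethoxy)-2-(2-methylbut-3-en-2-yl)-5-(2-methylbut-3-yn-2-yloxy)phenyl]-4H-chromen-4-one, via trans-chalcone epoxide 12 (not isolated), via trans-dihydroflavonol 13 (not isolated)
Conditions: 30 % H2O2, NaOH (2 M aq), MeOH–THF, 0 °C to rt
Reagents that add atoms: hydrogen peroxide, OO
Why: Algar–Flynn–Oyamada reaction; hydroperoxide epoxidises only the electron-poor enone (Weitz–Scheffer), the 2'-phenoxide opens the epoxide at the benzylic carbon activated by the para OMOM group (6-endo), and the dihydroflavonol is dehydrogenated in the same medium, so the two transient trans centres are erased while the isolated alkenes and the alkyne stay untouched.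

Step 10
Reactants: 14 the 3-hydroxyflavone of step 9
Product: 15 3,7-bis(methoxymethoxy)-5-(3-methylbut-2-enyloxy)-2-[4-(methoxymethoxy)-2-(2-methylbut-3-en-2-yl)-5-(2-methylbut-3-yn-2-yloxy)phenyl]-4H-chromen-4-one
Conditions: MOMCl (1.5 equiv), K2CO3 (2 equiv), acetone, 40 °C
Reagents that add atoms: chloromethyl methyl ether (MOMCl), COCCl
Why: Williamson-type protection of the only free hydroxyl; it keeps O3 from adding to the quinone methide of the next step and keeps the flavonol from oxidising at high temperature.

Step 11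
Reactants: 15 the bis-ether precursor of step 10
Product: 19 5-hydroxy-3,7-bis(methoxymethoxy)-8-(3-methylbut-2-enyl)-2-[8-(methoxymethoxy)-2,2-dimethyl-6-(2-methylbut-3-en-2-yl)-2H-chromen-5-yl]-4H-chromen-4-one, via vinyl ortho-quinone methide 16 (not isolated), via pyran-closed O5-prenyl ether 17 (not isolated), via C6 ortho-dienone 18 (not isolated)
Conditions: PhNEt2 (degassed), Ar, 140 °C, then 205 °C
Reagents that add atoms: none
Why: In ring B heat drives the aryl propargyl Claisen [3,3] shift from O3' to C2', enolisation gives the 2'-allenyl-3'-phenol, a 1,5-hydrogen shift from O–H to the central allene carbon gives the (Z)-vinyl ortho-quinone methide 16, and its oxa-6π electrocyclisation re-forms the O3'–C(CH3)2 bond and re-aromatises ring B to give 17. At the higher temperature the O5 prenyl ether of ring A undergoes an aromatic Claisen shift to C6 (dienone 18), a Cope shift to C8 and tautomerisation, which frees the chelated 5-OH and leaves a normal prenyl group on C8. The closest known reaction types are the thermal 2,2-dimethylchromene synthesis from aryl 1,1-dimethylpropargyl ethers and the para-Claisen–Cope relay of 5-O-prenylflavonoids, here run in one flask so that two of the three C5 units move from oxygen to carbon in one operation. Ring D is the only ring closed, and the mode is a thermal disrotatory 6π electrocyclic closure at the O–C bond of the array O=C3'–C2'=CH–CH=C(CH3)2, the arene–carbon bond C2'–CH having been made earlier in the same cascade by the [3,3] shift. No stereocentre remains, since C6 of 18 is erased by the Cope shift and tautomerisation, and the Z geometry of 16 needed for closure follows from the suprafacial hydrogen shift within the allenylphenol. The step needs regiocontrol in both rings and chemoselectivity: C4' (OMOM) and C4a are substituted, so shifts there are reversible dead ends; the 1,1-dimethylallyl group of 18 is squeezed between C5=O and the 7-OMOM group, so the Cope shift should outrun enolisation; the 3-OMOM group keeps O3 from capturing 16; and the C6' 1,1-dimethylallyl group has no [3,3] partner.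

Step 12
Reactants: 19 the tri-MOM ether of step 11
Product: 20 3,5,7-trihydroxy-2-[8-hydroxy-2,2-dimethyl-6-(2-methylbut-3-en-2-yl)-2H-chromen-5-yl]-8-(3-methylbut-2-enyl)-4H-chromen-4-one (CNP0241222.0)
Conditions: 3 M aq HCl–MeOH (1:10), 50 °C
Reagents that add atoms: none
Why: Acid-catalysed acetal exchange (MOM cleavage) under the mild methanolic conditions customary for prenylated flavonoids, which should free O3, O7 and O4' without protonating the prenyl, pyran or 1,1-dimethylallyl alkenes.

Compound list
1 | 2,4,6-trihydroxyacetophenone | CC(=O)c1c(O)cc(O)cc1O | starting material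
2 | 1-[2,6-dihydroxy-4-(methoxymethoxy)phenyl]ethanone | CC(=O)c1c(O)cc(OCOC)cc1O | intermediate
3 | 1-[2-hydroxy-4-(methoxymethoxy)-6-(3-methylbut-2-enyloxy)phenyl]ethanone (fragment A) | CC(=O)c1c(O)cc(OCOC)cc1OCC=C(C)C | intermediate
4 | 2-bromo-4,5-dimethoxybenzaldehyde | COc1cc(Br)c(C=O)cc1OC | starting material
5 | 2-bromo-4,5-dihydroxybenzaldehyde | Oc1cc(Br)c(C=O)cc1O | intermediate
6 | 2-bromo-5-hydroxy-4-(methoxymethoxy)benzaldehyde | COCOc1cc(Br)c(C=O)cc1O | intermediate
7 | 4-bromo-5-(dimethoxymethyl)-2-(methoxymethoxy)phenol | COCOc1cc(Br)c(C(OC)OC)cc1O | intermediate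
8 | 5-(dimethoxymethyl)-2-(methoxymethoxy)-4-(2-methylbut-3-en-2-yl)phenol (not isolated) | COCOc1cc(C(C)(C)C=C)c(C(OC)OC)cc1O | intermediate
9 | 5-hydroxy-4-(methoxymethoxy)-2-(2-methylbut-3-en-2-yl)benzaldehyde | COCOc1cc(C(C)(C)C=C)c(C=O)cc1O | intermediate
10 | 4-(methoxymethoxy)-2-(2-methylbut-3-en-2-yl)-5-(2-methylbut-3-yn-2-yloxy)benzaldehyde (fragment B) | COCOc1cc(C(C)(C)C=C)c(C=O)cc1OC(C)(C)C#C | intermediate
11 | (E)-chalcone from 3 and 10 | COCOc1cc(O)c(C(=O)/C=C/c2cc(OC(C)(C)C#C)c(OCOC)cc2C(C)(C)C=C)c(OCC=C(C)C)c1 | intermediate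
12 | trans-epoxide of chalcone 11 (racemic, one enantiomer drawn, not isolated) | COCOc1cc(O)c(C(=O)[C@H]2O[C@@H]2c3cc(OC(C)(C)C#C)c(OCOC)cc3C(C)(C)C=C)c(OCC=C(C)C)c1 | intermediate
13 | trans-2,3-dihydroflavonol (racemic, one enantiomer drawn, not isolated) | C=CC(C)(C)c1cc(OCOC)c(OC(C)(C)C#C)cc1[C@@H]2[C@H](C(=O)c3c(OCC=C(C)C)cc(OCOC)cc3O2)O | intermediate
14 | 3-hydroxy-7-(methoxymethoxy)-5-(3-methylbut-2-enyloxy)-2-[4-(methoxymethoxy)-2-(2-methylbut-3-en-2-yl)-5-(2-methylbut-3-yn-2-yloxy)phenyl]-4H-chromen-4-one | COCOc1cc(OCC=C(C)C)c2c(c1)oc(-c1cc(OC(C)(C)C#C)c(OCOC)cc1C(C)(C)C=C)c(O)c2=O | intermediate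
15 | 3,7-bis(methoxymethoxy)-5-(3-methylbut-2-enyloxy)-2-[4-(methoxymethoxy)-2-(2-methylbut-3-en-2-yl)-5-(2-methylbut-3-yn-2-yloxy)phenyl]-4H-chromen-4-one | COCOc1cc(OCC=C(C)C)c2c(c1)oc(-c1cc(OC(C)(C)C#C)c(OCOC)cc1C(C)(C)C=C)c(OCOC)c2=O | intermediate
16 | (Z)-vinyl ortho-quinone methide of ring B: C3'=O, C2'=CH–CH=C(CH3)2 (not isolated) | O=C1C(OCOC)=CC(C(C)(C)C=C)=C(c2oc3cc(OCOC)cc(OCC=C(C)C)c3c(=O)c2OCOC)/C1=C/C=C(C)C | intermediate
17 | ring D closed, O5 prenyl ether still in place (not isolated) | C=CC(C)(C)c1cc(OCOC)c2c(c1-c1oc3cc(OCOC)cc(OCC=C(C)C)c3c(=O)c1OCOC)C=CC(C)(C)O2 | intermediate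
18 | ring A ortho-dienone: C5=O, C6(H)(1,1-dimethylallyl) (racemic at C6, not isolated) | C=CC(C)(C)c1cc(OCOC)c2c(c1C4=C(OCOC)C(=O)C5=C(O4)C=C(OCOC)C(C(C)(C)C=C)C5=O)C=CC(C)(C)O2 | intermediate
19 | 5-hydroxy-3,7-bis(methoxymethoxy)-8-(3-methylbut-2-enyl)-2-[8-(methoxymethoxy)-2,2-dimethyl-6-(2-methylbut-3-en-2-yl)-2H-chromen-5-yl]-4H-chromen-4-one | C=CC(C)(C)c1cc(OCOC)c2c(c1-c1oc3c(CC=C(C)C)c(OCOC)cc(O)c3c(=O)c1OCOC)C=CC(C)(C)O2 | intermediate
20 | 3,5,7-trihydroxy-2-[8-hydroxy-2,2-dimethyl-6-(2-methylbut-3-en-2-yl)-2H-chromen-5-yl]-8-(3-methylbut-2-enyl)-4H-chromen-4-one (CNP0241222.0) | C=CC(C)(C)c1cc(O)c2c(c1-c1oc3c(CC=C(C)C)c(O)cc(O)c3c(=O)c1O)C=CC(C)(C)O2 | target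

Total step count: 12.
Longest linear sequence: 10 steps (steps 3 to 12, from 4).

Steps most likely to fail

1) Step 11.
- What may go wrong: the [3,3] shift into the crowded C2' position next to the C2–C1' axis may be slow. At the temperature then needed, thermal loss of the O-bound C5 units may compete. The C6 dienone may also enolise before the Cope shift, which would break the relay in ring A.
- Fallback: it sets out from 15, returns at 19, lowers the barrier of the shift and reaches the quinone methide by oxidation instead of by heat.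
- Semi-hydrogenation of the alkyne (H2, Pd/CaCO3 poisoned with Pb(OAc)2, quinoline, EtOAc) should give the 3'-O-(2-methylbut-3-en-2-yl) ether F5.
- Its tertiary allyl ether undergoes the Claisen shift to C2' far more easily than the propargyl ether. With Eu(fod)3 (10 mol %) in PhCl at 85–110 °C, where the lanthanide chelates C4=O and O5, the ring A relay should run as well, giving the 2',8-diprenyl-3',5-diphenol F6.
- DDQ (1.1 equiv, benzene, rt to 60 °C) should then abstract hydride from the benzylic CH2 of the 2'-prenyl group of the electron-rich ring B phenol. This generates the same vinyl ortho-quinone methide 16-type array, which closes ring D by oxa-6π electrocyclisation to 19.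
- The 8-prenyl group sits on the acyl-deactivated ring next to a protected O7 and should be spared.

2) Step 6.
- What may go wrong: the allylpalladium intermediate may slip (σ–π–σ) before reductive elimination, which would place a linear prenyl group on the arene. Oxidative addition to the bromide para to a phenoxide and ortho to the acetal may be sluggish. The boronate may protodeboronate.
- Fallback: it sets out from 7, returns at 8, and builds the quaternary benzylic carbon by enolate arylation followed by olefination.
- Coupling of 7 with the Reformatsky reagent BrZnC(CH3)2CO2CH3 (2.5 equiv, Pd(dba)2, P(t-Bu)3, THF, 60 °C) should give methyl 2-[2-(dimethoxymethyl)-4-hydroxy-5-(methoxymethoxy)phenyl]-2-methylpropanoate F1.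
- i-Bu2AlH (toluene, −78 °C) should give 2-[2-(dimethoxymethyl)-4-hydroxy-5-(methoxymethoxy)phenyl]-2-methylpropanal F2.
- Wittig methylenation (Ph3PCH3Br, KOt-Bu, THF, 0 °C, one extra equivalent for the phenol) should give 8, which is hydrolysed to 9 as in step 6.

3) Step 9.
- What may go wrong: the 6'-alkoxy group twists the aroyl unit and the ortho tert-alkyl group shields the benzylic carbon. Under basic conditions the phenoxide may therefore open the epoxide at the α carbon (5-exo), which diverts material into the aurone manifold.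
- Fallback: it sets out from 11, returns at 13, and steers the opening by acid on an isolated epoxide.
- Silylation (TBSOTf, 2,6-lutidine, CH2Cl2) should give the 2'-O-TBS chalcone F3.
- Weitz–Scheffer epoxidation (t-BuOOH, DBU, toluene, rt) should give the racemic trans-epoxide F4.
- HF·pyridine (THF, 0 °C) should remove the silyl group and protonate the epoxide. Cleavage then occurs at the benzylic carbon, which is stabilised by the para OMOM group, and the freed phenol closes ring C 6-endo to 13.
- 13 is then dehydrogenated to 14 in the alkaline peroxide medium of step 9.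

Further compounds
F1 | step 6 | methyl 2-[2-(dimethoxymethyl)-4-hydroxy-5-(methoxymethoxy)phenyl]-2-methylpropanoate | COCOc1cc(C(C)(C)C(=O)OC)c(C(OC)OC)cc1O
F2 | step 6 | 2-[2-(dimethoxymethyl)-4-hydroxy-5-(methoxymethoxy)phenyl]-2-methylpropanal | COCOc1cc(C(C)(C)C=O)c(C(OC)OC)cc1O
F3 | step 9 | 2'-O-(tert-butyldimethylsilyl) ether of chalcone 11 | COCOc1cc(O[Si](C)(C)C(C)(C)C)c(C(=O)/C=C/c2cc(OC(C)(C)C#C)c(OCOC)cc2C(C)(C)C=C)c(OCC=C(C)C)c1
F4 | step 9 | trans-epoxide of F3 (racemic, one enantiomer drawn) | COCOc1cc(O[Si](C)(C)C(C)(C)C)c(C(=O)[C@H]2O[C@@H]2c3cc(OC(C)(C)C#C)c(OCOC)cc3C(C)(C)C=C)c(OCC=C(C)C)c1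
F5 | step 11 | 3,7-bis(methoxymethoxy)-5-(3-methylbut-2-enyloxy)-2-[4-(methoxymethoxy)-2-(2-methylbut-3-en-2-yl)-5-(2-methylbut-3-en-2-yloxy)phenyl]-4H-chromen-4-one | COCOc1cc(OCC=C(C)C)c2c(c1)oc(-c1cc(OC(C)(C)C=C)c(OCOC)cc1C(C)(C)C=C)c(OCOC)c2=O
F6 | step 11 | 5-hydroxy-2-[3-hydroxy-4-(methoxymethoxy)-6-(2-methylbut-3-en-2-yl)-2-(3-methylbut-2-enyl)phenyl]-3,7-bis(methoxymethoxy)-8-(3-methylbut-2-enyl)-4H-chromen-4-one | C=CC(C)(C)c1cc(OCOC)c(O)c(CC=C(C)C)c1-c1oc2c(CC=C(C)C)c(OCOC)cc(O)c2c(=O)c1OCOC
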